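The pyran ring (O1, C2, C3, C4, C4a, C8a) is not closed directly. Because O1 on C8a stands para to the C6 hydroxyl, the benzene ring is disguised as a cross-conjugated cyclohexadienone (C6 as carbonyl) whose spiro carbon C8a carries a 2,5-dihydrofuran (O1, C2, C3=C4). A Lewis-acid dienone–phenol rearrangement shifts vinyl carbon C4 from C8a to C4a: in one operation the five-membered ring grows into the 2H-pyran, the arene and the phenol appear, and both spiro epimers converge. C2 is set earlier by Sharpless epoxidation of geranylgeraniol and its C–O bond is never broken. The precursor, a 1-oxaspiro[4.5]decatrienone, comes from oxidative dearomatisation of a (Z)-alkenylphenol.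

Key step: step 7

Remark: C2 of the target is S by CIP analysis (O1 > C3 > side-chain CH2 > CH3), i.e. opposite in space to the natural tocotrienols; all-E geranylgeraniol (1) and 4-iodo-3-methylphenol (7) are taken as catalogue compounds.

Step 1
Reactants: 1 (2E,6E,10E)-geranylgeraniol
Product: 2 [(2S,3S)-3-methyl-3-[(3E,7E)-4,8,12-trimethyltrideca-3,7,11-trien-1-yl]oxiran-2-yl]methanol
Conditions: Ti(OiPr)4 (cat.), L-(+)-diethyl tartrate (cat.), t-BuOOH, 4 Å MS, CH2Cl2, −20 °C
Reagents that add atoms: tert-butyl hydroperoxide, CC(C)(C)OO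
Why: Sharpless asymmetric epoxidation, in which the titanium tartrate binds the allylic hydroxyl so that only the 2,3-alkene reacts and L-(+)-DET directs oxygen to the face that gives the (2S,3S)-epoxide, as with geraniol.

Step 2
Reactants: 2 [(2S,3S)-3-methyl-3-[(3E,7E)-4,8,12-trimethyltrideca-3,7,11-trien-1-yl]oxiran-2-yl]methanol
Product: 3 (2R,3S)-2-(chloromethyl)-3-methyl-3-[(3E,7E)-4,8,12-trimethyltrideca-3,7,11-trien-1-yl]oxirane
Conditions: PPh3, CCl4, NaHCO3, reflux
Reagents that add atoms: carbon tetrachloride, ClC(Cl)(Cl)Cl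
Why: Appel chlorination by SN2 at the primary carbon should leave the epoxide and both stereocentres untouched (the descriptor at C2 changes to R only through CIP priority).

Step 3
Reactants: 3 (2R,3S)-2-(chloromethyl)-3-methyl-3-[(3E,7E)-4,8,12-trimethyltrideca-3,7,11-trien-1-yl]oxirane
Product: 6 (3S,6E,10E)-3,7,11,15-tetramethylhexadeca-6,10,14-trien-1-yn-3-ol, via lithium chloroalkenyl alkoxide 4 (not isolated), via dilithium alkynide alkoxide 5 (not isolated)
Conditions: n-BuLi (3.3 equiv), THF, −40 °C; then aq. NH4Cl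
Reagents that add atoms: none
Why: Base-induced fragmentation of a 2,3-epoxy chloride to a propargylic alcohol (deprotonation at CH2Cl, β-elimination that opens the epoxide, then dehydrochlorination) never breaks the C3–O bond, so the tertiary carbinol should keep the S configuration.

Step 4
Reactants: 6 (3S,6E,10E)-3,7,11,15-tetramethylhexadeca-6,10,14-trien-1-yn-3-ol; 7 4-iodo-3-methylphenol
Product: 8 4-[(3S,6E,10E)-3-hydroxy-3,7,11,15-tetramethylhexadeca-6,10,14-trien-1-yn-1-yl]-3-methylphenol
Conditions: PdCl2(PPh3)2 (3 mol %), CuI (5 mol %), Et3N, THF, rt, degassed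
Reagents that add atoms: none
Why: Sonogashira coupling of an aryl iodide at room temperature should tolerate the free phenol and the tertiary alcohol, and with the hydroxyl para to the alkyne no benzofuran can form.

Step 5
Reactants: 8 4-[(3S,6E,10E)-3-hydroxy-3,7,11,15-tetramethylhexadeca-6,10,14-trien-1-yn-1-yl]-3-methylphenol
Product: 9 4-[(1Z,3S,6E,10E)-3-hydroxy-3,7,11,15-tetramethylhexadeca-1,6,10,14-tetraen-1-yl]-3-methylphenol
Conditions: H2 (1 atm), Lindlar catalyst, quinoline, EtOAc, rt, stopped after 1 equiv H2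
Reagents that add atoms: none
Why: Lindlar semihydrogenation adds hydrogen syn to give the Z-alkene, which places the tertiary hydroxyl over the arene ipso carbon, while the trisubstituted alkenes should not be reduced.

Step 6
Reactants: 9 4-[(1Z,3S,6E,10E)-3-hydroxy-3,7,11,15-tetramethylhexadeca-1,6,10,14-tetraen-1-yl]-3-methylphenol
Product: 10 (2S)-2,6-dimethyl-2-[(3E,7E)-4,8,12-trimethyltrideca-3,7,11-trien-1-yl]-1-oxaspiro[4.5]deca-3,6,9-trien-8-one (both C5 epimers)
Conditions: PhI(OAc)2 (1.05 equiv), MeCN, 0 °C; then aq. NaHCO3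
Reagents that add atoms: none
Why: Iodine(III) oxidative dearomatisation of a para-substituted phenol with 5-exo capture of the ipso carbon by the tethered tertiary hydroxyl (spiroetherification) leaves C2 untouched; the spiro stereocentre forms without control, which does not matter because step 7 destroys it.

Step 7
Reactants: 10 (2S)-2,6-dimethyl-2-[(3E,7E)-4,8,12-trimethyltrideca-3,7,11-trien-1-yl]-1-oxaspiro[4.5]deca-3,6,9-trien-8-one (both C5 epimers)
Product: 11 (2S)-2,8-dimethyl-2-[(3E,7E)-4,8,12-trimethyltrideca-3,7,11-trien-1-yl]-2H-chromen-6-ol (CNP0242881.1)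
Conditions: BF3·OEt2 (0.3 equiv), CH2Cl2, −78 to −30 °C; Et3N then aq. NaHCO3 quench; light excluded
Reagents that add atoms: none
Why: BF3 binds the dienone carbonyl (future C6–O) to give an oxy-pentadienyl cation with positive charge on both carbons flanking the spiro centre, the vinyl carbon (future C4) shifts 1,2 from the spiro carbon (future C8a) to the unsubstituted neighbour (future C4a), and the oxygen-stabilised cation that results loses the C4a proton to give the aromatic chromenol. The closest known reaction type is the acid-promoted dienone–phenol rearrangement of 4,4-disubstituted cyclohexa-2,5-dienones, including 1-oxaspiro[4.5]decadienones that give chroman-6-ols. The six-membered ring is closed by ring enlargement and not by cyclisation: the migrating sp2 carbon bridges C8a and C4a in a cyclopropylcarbinyl-type (formally 3-exo-trig) transition structure that opens towards the oxygen-bearing carbon, so the dihydrofuran grows by one atom. No stereocentre is created: the C2–O1 and C2–C3 bonds are never broken, so C2 keeps the S configuration set in step 1, and the spiro stereocentre vanishes on aromatisation, so both epimers of 10 converge on one product. Two selectivities are needed: carbon rather than oxygen must migrate, which is secured because only carbon migration leaves a cation stabilised by O1; and the shift must end at the CH neighbour rather than the methyl-bearing one, which is secured because a shift to the methyl-bearing carbon gives a cation that cannot lose a proton and should return by the fast reverse vinyl shift, whereas the shift to the CH carbon is made irreversible by aromatisation. Substoichiometric Lewis acid at low temperature is chosen to spare the tertiary allylic ether and the trisubstituted alkenes.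

Compound list
1 | (2E,6E,10E)-geranylgeraniol | CC(C)=CCC/C(C)=C/CC/C(C)=C/CC/C(C)=C/CO | starting material
2 | [(2S,3S)-3-methyl-3-[(3E,7E)-4,8,12-trimethyltrideca-3,7,11-trien-1-yl]oxiran-2-yl]methanol | CC(C)=CCC/C(C)=C/CC/C(C)=C/CC[C@]1(C)O[C@H]1CO | intermediate
3 | (2R,3S)-2-(chloromethyl)-3-methyl-3-[(3E,7E)-4,8,12-trimethyltrideca-3,7,11-trien-1-yl]oxirane | CC(C)=CCC/C(C)=C/CC/C(C)=C/CC[C@]1(C)O[C@H]1CCl | intermediate
4 | lithium (3S,6E,10E)-1-chloro-3,7,11,15-tetramethylhexadeca-1,6,10,14-tetraen-3-olate (C1=C2 geometry not defined) | CC(C)=CCC/C(C)=C/CC/C(C)=C/CC[C@@]([O-])(C)C=CCl.[Li+] | intermediate (not isolated)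
5 | dilithium salt (alkynide and alkoxide) of (3S,6E,10E)-3,7,11,15-tetramethylhexadeca-6,10,14-trien-1-yn-3-ol | CC(C)=CCC/C(C)=C/CC/C(C)=C/CC[C@@]([O-])(C)C#[C-].[Li+].[Li+] | intermediate (not isolated)
6 | (3S,6E,10E)-3,7,11,15-tetramethylhexadeca-6,10,14-trien-1-yn-3-ol | CC(C)=CCC/C(C)=C/CC/C(C)=C/CC[C@@](O)(C)C#C | intermediate
7 | 4-iodo-3-methylphenol | Cc1cc(O)ccc1I | starting material
8 | 4-[(3S,6E,10E)-3-hydroxy-3,7,11,15-tetramethylhexadeca-6,10,14-trien-1-yn-1-yl]-3-methylphenol | CC(C)=CCC/C(C)=C/CC/C(C)=C/CC[C@@](O)(C)C#Cc1ccc(O)cc1C | intermediate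
9 | 4-[(1Z,3S,6E,10E)-3-hydroxy-3,7,11,15-tetramethylhexadeca-1,6,10,14-tetraen-1-yl]-3-methylphenol | CC(C)=CCC/C(C)=C/CC/C(C)=C/CC[C@@](O)(C)/C=C\c1ccc(O)cc1C | intermediate
10 | (2S)-2,6-dimethyl-2-[(3E,7E)-4,8,12-trimethyltrideca-3,7,11-trien-1-yl]-1-oxaspiro[4.5]deca-3,6,9-trien-8-one (both C5 epimers; C5 left undefined) | CC(C)=CCC/C(C)=C/CC/C(C)=C/CC[C@@]1(C)C=CC2(O1)C=CC(=O)C=C2C | intermediate
11 | (2S)-2,8-dimethyl-2-[(3E,7E)-4,8,12-trimethyltrideca-3,7,11-trien-1-yl]-2H-chromen-6-ol (CNP0242881.1) | CC(C)=CCC/C(C)=C/CC/C(C)=C/CC[C@@]1(C)C=Cc2cc(O)cc(C)c2O1 | target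

Total step count: 7. Longest linear sequence: 7 steps (1 to 11).

Steps most likely to fail

Step 7. The Lewis acid may ionise the tertiary allylic C2–O1 bond instead of activating the dienone (loss of configuration or elimination). The vinyl group may also shift to the methyl-bearing carbon and be followed by a methyl shift, or the acid may start cyclisation of the polyene. The fallback keeps the ring enlargement but removes the allylic ether; it sets out from 9 and comes back at 11. Diimide (2-nitrobenzenesulfonyl hydrazide, Et3N, rt) should reduce only the disubstituted Z-alkene to give 4-[(3S,6E,10E)-3-hydroxy-3,7,11,15-tetramethylhexadeca-6,10,14-trien-1-yl]-3-methylphenol F1. PhI(OAc)2 in MeCN should then give the saturated spiro ether (2S)-2,6-dimethyl-2-[(3E,7E)-4,8,12-trimethyltrideca-3,7,11-trien-1-yl]-1-oxaspiro[4.5]deca-6,9-dien-8-one F2. BF3·OEt2 should enlarge its tetrahydrofuran by migration of the sp3 carbon to the chromanol (2S)-2,8-dimethyl-2-[(3E,7E)-4,8,12-trimethyltrideca-3,7,11-trien-1-yl]-3,4-dihydro-2H-chromen-6-ol F3. Acetylation (Ac2O, pyridine) gives the chromanyl acetate F4, DDQ dehydrogenation (dioxane, reflux) introduces the C3=C4 bond to give the chromenyl acetate F5, and K2CO3 in MeOH releases 11.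

Step 6. The cationic character of the oxidised phenol is spread through the styrene onto C3, so capture by acetate at that carbon, over-oxidation, or rearrangement of the product in the flask may outrun spiroetherification. The fallback makes the C8a–O1 bond by ionisation at the ring carbon instead of by oxidation of the arene; it sets out from 6 and comes back at 10. The dianion of 6 (n-BuLi, 2 equiv, THF, −78 °C) should add 1,2 to 4,4-dimethoxy-2-methylcyclohexa-2,5-dien-1-one F6 (one step from 4-methoxy-2-methylphenol with PhI(OAc)2 in MeOH). This gives 1-[(3S,6E,10E)-3-hydroxy-3,7,11,15-tetramethylhexadeca-6,10,14-trien-1-yn-1-yl]-4,4-dimethoxy-2-methylcyclohexa-2,5-dien-1-ol F7. Lindlar semihydrogenation gives the (Z)-ene-1,4-diol 1-[(1Z,3S,6E,10E)-3-hydroxy-3,7,11,15-tetramethylhexadeca-1,6,10,14-tetraen-1-yl]-4,4-dimethoxy-2-methylcyclohexa-2,5-dien-1-ol F8. Catalytic camphorsulfonic acid in dry CH2Cl2 over 4 Å MS should ionise only the doubly allylic ring carbinol; the C2 hydroxyl then closes the dihydrofuran with its own C–O bond intact. The product is the spiro ketal (2S)-8,8-dimethoxy-2,6-dimethyl-2-[(3E,7E)-4,8,12-trimethyltrideca-3,7,11-trien-1-yl]-1-oxaspiro[4.5]deca-3,6,9-triene F9, and aqueous oxalic acid in THF hydrolyses the ketal to 10.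

Step 5. The hydrogenation may run on to the alkane, or the electron-rich styrene may isomerise from Z to E on the catalyst. The fallback fixes the alkene geometry before the C–C coupling; it sets out from 6 and comes back at 9, replacing steps 4 and 5. Rhodium-catalysed trans-hydroboration of the terminal alkyne ([Rh(cod)Cl]2, P(i-Pr)3, Et3N, pinacolborane) should give the (Z)-alkenylboronate (1Z,3S,6E,10E)-3,7,11,15-tetramethyl-1-(4,4,5,5-tetramethyl-1,3,2-dioxaborolan-2-yl)hexadeca-1,6,10,14-tetraen-3-ol F10. Suzuki–Miyaura coupling with 7 (Pd(dppf)Cl2, K3PO4, THF/H2O, 40 °C) then proceeds with retention of the alkene geometry to give 9.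

Further compounds
F1 | step 7 | 4-[(3S,6E,10E)-3-hydroxy-3,7,11,15-tetramethylhexadeca-6,10,14-trien-1-yl]-3-methylphenol | CC(C)=CCC/C(C)=C/CC/C(C)=C/CC[C@@](O)(C)CCc1ccc(O)cc1C
F2 | step 7 | (2S)-2,6-dimethyl-2-[(3E,7E)-4,8,12-trimethyltrideca-3,7,11-trien-1-yl]-1-oxaspiro[4.5]deca-6,9-dien-8-one (both C5 epimers) | CC(C)=CCC/C(C)=C/CC/C(C)=C/CC[C@@]1(C)CCC2(O1)C=CC(=O)C=C2C
F3 | step 7 | (2S)-2,8-dimethyl-2-[(3E,7E)-4,8,12-trimethyltrideca-3,7,11-trien-1-yl]-3,4-dihydro-2H-chromen-6-ol | CC(C)=CCC/C(C)=C/CC/C(C)=C/CC[C@@]1(C)CCc2cc(O)cc(C)c2O1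
F4 | step 7 | (2S)-2,8-dimethyl-2-[(3E,7E)-4,8,12-trimethyltrideca-3,7,11-trien-1-yl]-3,4-dihydro-2H-chromen-6-yl acetate | CC(C)=CCC/C(C)=C/CC/C(C)=C/CC[C@@]1(C)CCc2cc(OC(C)=O)cc(C)c2O1
F5 | step 7 | (2S)-2,8-dimethyl-2-[(3E,7E)-4,8,12-trimethyltrideca-3,7,11-trien-1-yl]-2H-chromen-6-yl acetate | CC(C)=CCC/C(C)=C/CC/C(C)=C/CC[C@@]1(C)C=Cc2cc(OC(C)=O)cc(C)c2O1
F6 | step 6 | 4,4-dimethoxy-2-methylcyclohexa-2,5-dien-1-one | COC1(OC)C=CC(=O)C(C)=C1
F7 | step 6 | 1-[(3S,6E,10E)-3-hydroxy-3,7,11,15-tetramethylhexadeca-6,10,14-trien-1-yn-1-yl]-4,4-dimethoxy-2-methylcyclohexa-2,5-dien-1-ol (both C1 epimers) | CC(C)=CCC/C(C)=C/CC/C(C)=C/CC[C@@](O)(C)C#CC1(O)C=CC(OC)(OC)C=C1C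
F8 | step 6 | 1-[(1Z,3S,6E,10E)-3-hydroxy-3,7,11,15-tetramethylhexadeca-1,6,10,14-tetraen-1-yl]-4,4-dimethoxy-2-methylcyclohexa-2,5-dien-1-ol (both C1 epimers) | CC(C)=CCC/C(C)=C/CC/C(C)=C/CC[C@@](O)(C)/C=C\C1(O)C=CC(OC)(OC)C=C1C
F9 | step 6 | (2S)-8,8-dimethoxy-2,6-dimethyl-2-[(3E,7E)-4,8,12-trimethyltrideca-3,7,11-trien-1-yl]-1-oxaspiro[4.5]deca-3,6,9-triene (both C5 epimers) | CC(C)=CCC/C(C)=C/CC/C(C)=C/CC[C@@]1(C)C=CC2(O1)C=CC(OC)(OC)C=C2C
F10 | step 5 | (1Z,3S,6E,10E)-3,7,11,15-tetramethyl-1-(4,4,5,5-tetramethyl-1,3,2-dioxaborolan-2-yl)hexadeca-1,6,10,14-tetraen-3-ol | CC(C)=CCC/C(C)=C/CC/C(C)=C/CC[C@@](O)(C)/C=C\B1OC(C)(C)C(C)(C)O1
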